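## Retrosynthetic overview

1. Last step: one C4–C5 bond closes the tetrahydropyran and the ten-membered carbocycle together, in a chloride-terminated allene Prins macrocyclization of a C4 acetal tethered to the C8/C9 diol. This sets C4 and C6, brings in Cl and the C5 exo-methylene, and frees 9-OH.
2. The tethering acetal comes from a 9-hydroxy butenolide by acetal hydrolysis, lactol formation and intramolecular oxa-Michael addition (C8, C17).
3. The C8–C9 bond is made by Nozaki–Hiyama–Kishi union of a ring A aldehyde with a 4-bromo-5-allenyl butenolide (C9).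
4. Ring A comes from (S)-carvone: syn-aldol (C2), methylation (C1), Criegee rearrangement (14-OAc), Luche reduction, allylic borylation and allylboration of formaldehyde (C10, C9).
5. The lactone comes from ethyl 2-methylacetoacetate via 3-methyltetronic acid, vinylogous Mukaiyama aldol with propynal (C7) and Myers allene synthesis. Ring order: ring A (chiral pool), γ-lactone, then tetrahydropyran and ten-membered ring together.

Assumptions: briarane numbering (C18 = methyl on C17, C19 = lactone carbonyl) and α/β (β = face of the C15 methyl) are used for all intermediates; the BINOL antipode in step 11 is the one that gives the 5S adduct; 17R is taken as the thermodynamically preferred C17 epimer. The route is a proposal and has not been run.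

## Route

Step 1
Reactants: 1 methyl 3,3-dimethoxypropanoate
Product: 2 3,3-dimethoxypropanal
Conditions: i-Bu2AlH (1.05 equiv), CH2Cl2, −78 °C; aq. KNaC4H4O6
Reagents that add atoms: none
Why: Low-temperature half-reduction of an ester stops at the aluminium hemiacetal, which gives the aldehyde on work-up; no stereocentre is formed.

Step 2
Reactants: 3 (S)-(+)-carvone; 2 3,3-dimethoxypropanal
Product: 6 (5S,6S)-6-[(1R)-1-hydroxy-3,3-dimethoxypropyl]-2-methyl-5-(prop-1-en-2-yl)cyclohex-2-en-1-one, via lithium enolate 4 (not isolated), via zirconium enolate 5 (not isolated)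
Conditions: LiN(i-Pr)2, THF, −78 °C; Cp2ZrCl2, −78 → −30 °C; 2, −78 °C; aq. NH4Cl
Reagents that add atoms: none
Why: Kinetic α′-deprotonation followed by a zirconium enolate aldol (syn-selective whatever the enolate geometry), with the aldehyde adding anti to the isopropenyl group, sets C2 as R; the ring centre formed here is provisional.

Step 3
Reactants: 6 syn-aldol
Product: 8 (5R,6R)-6-[(1R)-1-hydroxy-3,3-dimethoxypropyl]-2,6-dimethyl-5-(prop-1-en-2-yl)cyclohex-2-en-1-one, via dilithium alkoxide enolate 7 (not isolated)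
Conditions: LiN(i-Pr)2 (2.3 equiv), THF, −78 → −20 °C; MeI, DMPU, −78 → 0 °C
Reagents that add atoms: iodomethane, CI
Why: Fráter–Seebach-type dianion C-alkylation in which MeI attacks the enolate face anti to the neighbouring isopropenyl group, so the new methyl is β and the oxygenated chain α (quaternary C1, R), the alkoxide preventing β-elimination.

Step 4
Reactants: 8 methylated ketol
Product: 10 (1R)-1-[(1R,6S)-6-acetoxy-1,3-dimethyl-2-oxocyclohex-3-en-1-yl]-3,3-dimethoxypropyl acetate, via methoxy hydroperoxide 9 (not isolated)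
Conditions: O3, CH2Cl2/MeOH, −78 °C; then Ac2O, Et3N, DMAP, 0 → 40 °C
Reagents that add atoms: ozone, [O-][O+]=O; methanol, CO; acetic anhydride, CC(=O)OC(C)=O
Why: Ozonolysis of the electron-rich isopropenyl group in methanol and Criegee rearrangement of the derived peracetate turn C–C(CH3)=CH2 into C–OAc with retention at C14, while the same Ac2O acetylates 2-OH.

Step 5
Reactants: 10 diacetoxy enone
Product: 11 (1R)-1-[(1R,2R,6S)-6-acetoxy-2-hydroxy-1,3-dimethylcyclohex-3-en-1-yl]-3,3-dimethoxypropyl acetate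
Conditions: NaBH4, CeCl3·7H2O, MeOH, −40 °C
Reagents that add atoms: none
Why: Luche 1,2-reduction in which axial hydride attack on the half-chair with the C1 side chain pseudo-axial comes from the β face (anti to that chain, past the axial H14) and gives the 10α-alcohol.

Step 6
Reactants: 11 10α-allylic alcohol
Product: 12 (1R)-1-[(1R,2R,6S)-6-acetoxy-2-[(methoxycarbonyl)oxy]-1,3-dimethylcyclohex-3-en-1-yl]-3,3-dimethoxypropyl acetate
Conditions: ClCO2Me, pyridine, DMAP (cat.), CH2Cl2, 0 °C → rt
Reagents that add atoms: methyl chloroformate, COC(=O)Cl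
Why: Simple O-acylation to the allylic carbonate needed for copper-catalysed substitution; no stereocentre changes.

Step 7
Reactants: 12 allylic carbonate
Product: 14 (1R)-1-[(1R,2S,6S)-6-acetoxy-2-(hydroxymethyl)-1,3-dimethylcyclohex-3-en-1-yl]-3,3-dimethoxypropyl acetate, via allylboronate 13 (not isolated)
Conditions: B2pin2, CuCl (10 mol%), Xantphos (10 mol%), KOt-Bu (20 mol%), THF, rt; then (CH2O)n, 60 °C; aq. NH4Cl
Reagents that add atoms: formaldehyde (from paraformaldehyde), C=O
Why: Copper-catalysed γ-selective anti-SN2′ borylation puts boron on the β face of C12, and allylboration through the closed six-membered transition state forms the C9–C10 bond syn to boron on the β face, setting C10 (S) and restoring the C11=C12 alkene.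

Step 8
Reactants: 14 homoallylic alcohol
Product: 15 (1R)-1-[(1R,2S,6S)-6-acetoxy-2-formyl-1,3-dimethylcyclohex-3-en-1-yl]-3,3-dimethoxypropyl acetate
Conditions: Dess–Martin periodinane, NaHCO3, CH2Cl2, 0 °C
Reagents that add atoms: none
Why: Buffered Dess–Martin oxidation gives the β,γ-unsaturated aldehyde without base, so C10 is not epimerised and the alkene does not move into conjugation; the aldehyde is used at once.

Step 9
Reactants: 16 ethyl 2-methyl-3-oxobutanoate
Product: 18 3-methyltetronic acid (4-hydroxy-3-methylfuran-2(5H)-one), via bromo keto ester 17 (not isolated)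
Conditions: Br2, CHCl3, 0 °C → rt, 16 h; then neat, 110 °C
Reagents that add atoms: none
Why: Bromination with HBr-mediated migration of bromine to the γ-carbon, then thermal lactonization with loss of bromoethane, is the classical tetronic acid synthesis; no stereocentre.

Step 10
Reactants: 18 3-methyltetronic acid
Product: 19 4-bromo-3-methylfuran-2(5H)-one
Conditions: (COBr)2, DMF (cat.), CH2Cl2, 0 °C → rt
Reagents that add atoms: oxalyl bromide, O=C(Br)C(=O)Br
Why: Vilsmeier-type activation of the vinylogous acid and addition–elimination by bromide give the β-bromo butenolide.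

Step 11
Reactants: 19 4-bromo-3-methylfuran-2(5H)-one; 20 propynal
Product: 22 (5S)-4-bromo-5-(1-hydroxyprop-2-yn-1-yl)-3-methylfuran-2(5H)-one (major diastereomer, carbinol configuration immaterial), via silyloxyfuran 21 (not isolated)
Conditions: TMSOTf, Et3N, CH2Cl2, 0 °C; then 20, Ti(Oi-Pr)4 (20 mol%), (S)-BINOL (20 mol%), Et2O, −20 °C; 1 M HCl
Reagents that add atoms: none
Why: Catalytic asymmetric vinylogous Mukaiyama aldol at C5 of the 2-silyloxyfuran sets C7 under titanium–BINOL control, the major diastereomer being taken on after chromatography because the carbinol centre is erased in the next step.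

Step 12
Reactants: 22 propargylic alcohol
Product: 24 (5S)-4-bromo-3-methyl-5-(propa-1,2-dien-1-yl)furan-2(5H)-one, via propargylic diazene 23 (not isolated)
Conditions: 2-O2NC6H4SO2NHNH2, PPh3, DEAD, THF, −15 °C → rt
Reagents that add atoms: none
Why: Myers allene synthesis, in which Mitsunobu displacement by the sulfonylhydrazide, loss of sulfinic acid and retro-ene loss of N2 convert the propargylic alcohol into the terminal allene without touching C7.

Step 13
Reactants: 15 ring A aldehyde; 24 allenyl bromobutenolide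
Product: 25 (1R)-1-[(1R,2S,6S)-6-acetoxy-2-{(R)-hydroxy[(2S)-4-methyl-5-oxo-2-(propa-1,2-dien-1-yl)-2,5-dihydrofuran-3-yl]methyl}-1,3-dimethylcyclohex-3-en-1-yl]-3,3-dimethoxypropyl acetate
Conditions: CrCl2 (4 equiv), NiCl2 (1 mol%), DMSO/THF, rt
Reagents that add atoms: none
Why: Nozaki–Hiyama–Kishi coupling in which the alkenylchromium adds to the α-branched aldehyde under Felkin–Anh control (anti to the quaternary C1, the C11 alkene carbon next to the carbonyl oxygen), which gives 9R.

Step 14
Reactants: 25 hydroxy butenolide acetal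
Product: 28 bicyclic acetal (1R,2R,4R,7S,8R,9R,10S,14S,17R): C4 is bonded to O8 and O9 (1,3-dioxolane inside a seven-membered O9–C4 ring), C8 carries the spiro γ-lactone with 17-H, C7 the allenyl group, via hydroxy aldehyde 26 (not isolated), via lactol 27 (not isolated)
Conditions: PPTS, acetone/H2O (10:1), 45 °C; concentrate; CSA (0.2 equiv), CH2Cl2, rt; Et3N quench
Reagents that add atoms: water, O
Why: Proposed new method: hydrolysis unmasks the C4 aldehyde, 9-OH closes the seven-membered lactol, and its hydroxyl adds 5-exo under acid catalysis to the butenolide β-carbon C8 from the face on which O9 sits in the A1,3-minimised rotamer (H9 eclipsing C8=C17), which is the face syn to C6 and gives 8R, while C17 equilibrates through the reversible addition to the epimer with methyl anti to the C9 branch (17R); the closest known reaction type is the hemiacetal-tethered intramolecular oxa-Michael addition used to make protected syn-diols.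

Step 15
Reactants: 28 bicyclic acetal
Product: 30 target CNP0198838.2, (1R,2R,4S,6S,7R,8R,9R,10S,14S,17R)-2,14-diacetoxy-6-chloro-9-hydroxy-4,8-epoxybriara-5(16),11-diene 7,8-fused γ-lactone, via oxocarbenium ion 29 (not isolated)
Conditions: TiCl4 (2.5 equiv), CH2Cl2 (2 mM), −78 °C, 30 min; aq. NaHCO3
Reagents that add atoms: titanium tetrachloride, Cl[Ti](Cl)(Cl)Cl
Why: Proposed new method: TiCl4 opens the dioxolane acetal at the less hindered O9 to the eight-membered (Z)-oxocarbenium ion O8=C4, the central allene carbon C5 attacks C4 through a chair with the C3 and C9 bridge bonds axial (C4 becomes S), and the resulting 2-methylene allyl cation is captured by chloride at C6 on the exo face anti to the carbon bridge (6S, equatorial Cl), so one C–C bond closes the tetrahydropyran and the ten-membered carbocycle and work-up frees 9-OH; the closest known reaction types are Prins macrocyclization from cyclic acetals and halide-terminated Prins cyclization of homoallylic alcohols.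

## Compound list

1 | methyl 3,3-dimethoxypropanoate | COC(=O)CC(OC)OC | starting material
2 | 3,3-dimethoxypropanal | O=CCC(OC)OC | intermediate
3 | (S)-(+)-carvone, (5S)-2-methyl-5-(prop-1-en-2-yl)cyclohex-2-en-1-one | O=C1C[C@@H](C(C)=C)CC=C1C | starting material
4 | lithium α′-enolate of 3 | [Li]OC1=C[C@@H](C(C)=C)CC=C1C | intermediate
5 | chlorobis(cyclopentadienyl)zirconium enolate of 3 | Cl[Zr](OC1=C[C@@H](C(C)=C)CC=C1C)(C1C=CC=C1)C1C=CC=C1 | intermediate
6 | (5S,6S)-6-[(1R)-1-hydroxy-3,3-dimethoxypropyl]-2-methyl-5-(prop-1-en-2-yl)cyclohex-2-en-1-one | COC(OC)C[C@@H](O)[C@@H]1[C@@H](C(C)=C)CC=C(C)C1=O | intermediate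
7 | dilithium alkoxide enolate of 6 | COC(OC)C[C@@H](O[Li])C1=C(O[Li])C(C)=CC[C@@H]1C(C)=C | intermediate
8 | (5R,6R)-6-[(1R)-1-hydroxy-3,3-dimethoxypropyl]-2,6-dimethyl-5-(prop-1-en-2-yl)cyclohex-2-en-1-one | COC(OC)C[C@@H](O)[C@@]1(C)[C@@H](C(C)=C)CC=C(C)C1=O | intermediate
9 | (5S,6R)-5-(1-hydroperoxy-1-methoxyethyl)-6-[(1R)-1-hydroxy-3,3-dimethoxypropyl]-2,6-dimethylcyclohex-2-en-1-one (epimers at the peroxy carbon) | COC(OC)C[C@@H](O)[C@@]1(C)[C@@H](C(C)(OC)OO)CC=C(C)C1=O | intermediate
10 | (1R)-1-[(1R,6S)-6-acetoxy-1,3-dimethyl-2-oxocyclohex-3-en-1-yl]-3,3-dimethoxypropyl acetate | COC(OC)C[C@@H](OC(C)=O)[C@@]1(C)[C@@H](OC(C)=O)CC=C(C)C1=O | intermediate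
11 | (1R)-1-[(1R,2R,6S)-6-acetoxy-2-hydroxy-1,3-dimethylcyclohex-3-en-1-yl]-3,3-dimethoxypropyl acetate | COC(OC)C[C@@H](OC(C)=O)[C@@]1(C)[C@@H](OC(C)=O)CC=C(C)[C@H]1O | intermediate
12 | (1R)-1-[(1R,2R,6S)-6-acetoxy-2-[(methoxycarbonyl)oxy]-1,3-dimethylcyclohex-3-en-1-yl]-3,3-dimethoxypropyl acetate | COC(OC)C[C@@H](OC(C)=O)[C@@]1(C)[C@@H](OC(C)=O)CC=C(C)[C@H]1OC(=O)OC | intermediate
13 | (1R)-1-[(1R,4S,6S)-6-acetoxy-1,3-dimethyl-4-(4,4,5,5-tetramethyl-1,3,2-dioxaborolan-2-yl)cyclohex-2-en-1-yl]-3,3-dimethoxypropyl acetate | COC(OC)C[C@@H](OC(C)=O)[C@@]1(C)[C@@H](OC(C)=O)C[C@H](B2OC(C)(C)C(C)(C)O2)C(C)=C1 | intermediate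
14 | (1R)-1-[(1R,2S,6S)-6-acetoxy-2-(hydroxymethyl)-1,3-dimethylcyclohex-3-en-1-yl]-3,3-dimethoxypropyl acetate | COC(OC)C[C@@H](OC(C)=O)[C@@]1(C)[C@@H](OC(C)=O)CC=C(C)[C@@H]1CO | intermediate
15 | (1R)-1-[(1R,2S,6S)-6-acetoxy-2-formyl-1,3-dimethylcyclohex-3-en-1-yl]-3,3-dimethoxypropyl acetate | COC(OC)C[C@@H](OC(C)=O)[C@@]1(C)[C@@H](OC(C)=O)CC=C(C)[C@@H]1C=O | intermediate
16 | ethyl 2-methyl-3-oxobutanoate | CCOC(=O)C(C)C(C)=O | starting material
17 | ethyl 4-bromo-2-methyl-3-oxobutanoate | CCOC(=O)C(C)C(=O)CBr | intermediate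
18 | 3-methyltetronic acid, 4-hydroxy-3-methylfuran-2(5H)-one | CC1=C(O)COC1=O | intermediate
19 | 4-bromo-3-methylfuran-2(5H)-one | CC1=C(Br)COC1=O | intermediate
20 | propynal | C#CC=O | starting material
21 | [(4-bromo-3-methylfuran-2-yl)oxy]trimethylsilane | CC1=C(O[Si](C)(C)C)OC=C1Br | intermediate
22 | (5S)-4-bromo-5-(1-hydroxyprop-2-yn-1-yl)-3-methylfuran-2(5H)-one (single diastereomer, carbinol configuration not assigned) | CC1=C(Br)[C@H](C(O)C#C)OC1=O | intermediate
23 | (5S)-4-bromo-5-(1-diazenylprop-2-yn-1-yl)-3-methylfuran-2(5H)-one | CC1=C(Br)[C@H](C(N=N)C#C)OC1=O | intermediate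
24 | (5S)-4-bromo-3-methyl-5-(propa-1,2-dien-1-yl)furan-2(5H)-one | CC1=C(Br)[C@H](C=C=C)OC1=O | intermediate
25 | (1R)-1-[(1R,2S,6S)-6-acetoxy-2-{(R)-hydroxy[(2S)-4-methyl-5-oxo-2-(propa-1,2-dien-1-yl)-2,5-dihydrofuran-3-yl]methyl}-1,3-dimethylcyclohex-3-en-1-yl]-3,3-dimethoxypropyl acetate | COC(OC)C[C@@H](OC(C)=O)[C@@]1(C)[C@@H](OC(C)=O)CC=C(C)[C@@H]1[C@@H](O)C1=C(C)C(=O)O[C@H]1C=C=C | intermediate
26 | hydroxy aldehyde: 25 with the C4 dimethyl acetal replaced by CHO (3-oxopropyl acetate) | O=CC[C@@H](OC(C)=O)[C@@]1(C)[C@@H](OC(C)=O)CC=C(C)[C@@H]1[C@@H](O)C1=C(C)C(=O)O[C@H]1C=C=C | intermediate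
27 | seven-membered lactol of 26 (O9–C4 hemiacetal, both C4 anomers) | OC1C[C@@H](OC(C)=O)[C@@]2(C)[C@@H](OC(C)=O)CC=C(C)[C@@H]2[C@@H](O1)C1=C(C)C(=O)O[C@H]1C=C=C | intermediate
28 | bicyclic acetal (1R,2R,4R,7S,8R,9R,10S,14S,17R): C4 acetal carbon bonded to O8 and O9, spiro γ-lactone at C8, allenyl at C7, 2,14-diacetate | [C@@H]12C[C@@H](OC(C)=O)[C@@]3(C)[C@@H](OC(C)=O)CC=C(C)[C@@H]3[C@@H](O1)[C@]1(O2)[C@@H](C)C(=O)O[C@H]1C=C=C | intermediate
29 | eight-membered oxocarbenium ion O8=C4 with 9-O–TiCl3, chloride counter-ion | [O+]1=CC[C@@H](OC(C)=O)[C@@]3(C)[C@@H](OC(C)=O)CC=C(C)[C@@H]3[C@@H](O[Ti](Cl)(Cl)Cl)[C@@]12[C@@H](C)C(=O)O[C@H]2C=C=C.[Cl-] | intermediate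
30 | CNP0198838.2, (1R,2R,4S,6S,7R,8R,9R,10S,14S,17R)-2,14-diacetoxy-6-chloro-9-hydroxy-4,8-epoxybriara-5(16),11-diene 7,8-fused γ-lactone | C=C1[C@@H]2C[C@@H](OC(C)=O)[C@@]3(C)[C@@H](OC(C)=O)CC=C(C)[C@@H]3[C@@H](O)[C@]3(O2)[C@@H](C)C(=O)O[C@H]3[C@H]1Cl | target

## Step count and risks

Total step count: 15. Longest linear sequence: 11 steps (steps 1–8, then 13–15); the butenolide branch is steps 9–12.

The three steps most likely to fail:

Step 15 (allene Prins macrocyclization). The eight-membered oxocarbenium ion may close poorly, chloride may be captured at C16, or the allylic chloride may ionise again under TiCl4. Fallback, from 28 back to 30: the closure is run under Brønsted acid without a halide source (CF3CO2H, CH2Cl2, 0 °C), so that the allyl cation is captured reversibly by trifluoroacetate at its primary terminus. This gives the 5(6)-ene 16-trifluoroacetate F1. NaHCO3/MeOH removes only the trifluoroacetate and gives the primary allylic alcohol F2. SOCl2 (1.05 equiv, Et2O, −20 °C) then places chlorine on C6 by SNi′ collapse of the chlorosulfite on the exo face and returns the C5 exo-methylene, giving 30. The C–Cl bond thus comes from allylic transposition of an alcohol and not from cation capture.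

Step 14 (lactol oxa-Michael addition to a tetrasubstituted butenolide). The addition may be too slow or thermodynamically unfavourable. Fallback, from 25 back to 28: hydroxyl-directed nucleophilic epoxidation of the butenolide (t-BuOOH/n-BuLi, THF, −20 °C; the lithium alkoxide of 9-OH delivers the peroxide to the same face as in the main step) gives the 8,17-epoxy lactone F3. SmI2 (THF/MeOH, −78 °C) cleaves the α C–O bond and gives the 8,9-diol F4 (8-hydroxy, 17-H lactone). CSA (CH2Cl2, 4 Å sieves) then closes the dioxolane acetal with the C4 dimethyl acetal and returns 28.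

Step 13 (Nozaki–Hiyama–Kishi union). Nickel may engage the allene, or the Felkin preference at C9 may be low. Fallback, from 15 and 24 back to 25: bromine–magnesium exchange on 24 (i-PrMgCl·LiCl, THF, −40 °C) gives the alkenylmagnesium chloride F5, which adds to 15 without nickel. If 25 comes with much of its C9 epimer F6, the mixture is oxidised (Dess–Martin periodinane) to the C9 ketone F7. Reduction with BH3·SMe2 and the CBS oxazaborolidine (enantiomer chosen for the 9R alcohol) returns 25, so C9 is set by reagent-controlled reduction instead of substrate-controlled addition.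

## Further compounds

F1 | step 15 | 16-trifluoroacetoxy 5(6)-ene isomer of the cyclised product (2,14-diacetate, 9-OH, 4,8-ether, γ-lactone; no chlorine) | FC(F)(F)C(=O)OCC=1[C@@H]2C[C@@H](OC(C)=O)[C@@]3(C)[C@@H](OC(C)=O)CC=C(C)[C@@H]3[C@@H](O)[C@]3(O2)[C@@H](C)C(=O)O[C@H]3C=1
F2 | step 15 | 16-hydroxy 5(6)-ene primary allylic alcohol | OCC=1[C@@H]2C[C@@H](OC(C)=O)[C@@]3(C)[C@@H](OC(C)=O)CC=C(C)[C@@H]3[C@@H](O)[C@]3(O2)[C@@H](C)C(=O)O[C@H]3C=1
F3 | step 14 | 8,17-epoxy lactone of 25 (epoxide oxygen syn to the allenyl group) | COC(OC)C[C@@H](OC(C)=O)[C@@]1(C)[C@@H](OC(C)=O)CC=C(C)[C@@H]1[C@@H](O)[C@@]12O[C@@]2(C)C(=O)O[C@H]1C=C=C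
F4 | step 14 | 8,9-diol (8R-hydroxy, 17R-H γ-lactone) with C4 dimethyl acetal | COC(OC)C[C@@H](OC(C)=O)[C@@]1(C)[C@@H](OC(C)=O)CC=C(C)[C@@H]1[C@@H](O)[C@]1(O)[C@@H](C)C(=O)O[C@H]1C=C=C
F5 | step 13 | alkenylmagnesium chloride from 24 | CC1=C([Mg]Cl)[C@H](C=C=C)OC1=O
F6 | step 13 | C9 epimer (9S) of 25 | COC(OC)C[C@@H](OC(C)=O)[C@@]1(C)[C@@H](OC(C)=O)CC=C(C)[C@@H]1[C@H](O)C1=C(C)C(=O)O[C@H]1C=C=C
F7 | step 13 | C9 ketone of 25 | COC(OC)C[C@@H](OC(C)=O)[C@@]1(C)[C@@H](OC(C)=O)CC=C(C)[C@@H]1C(=O)C1=C(C)C(=O)O[C@H]1C=C=C
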